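## Retrosynthetic overview

1. The target is the Schenck-ene (C5–O) adduct of ovatodiolide 21: singlet oxygen adds to the 4E alkene, giving C5–OOH and the C4=C18 methylene in the last step.
2. Ovatodiolide 21 comes from cyclobutenyl ester 20 by one ring-opening/ring-closing metathesis cascade. It closes the butenolide (second ring) and then the 14-membered carbocycle (third ring).
3. Ester 20 is disconnected at the C10–O bond: enantioselective rhodium-catalysed addition of cyclobut-1-enecarboxylic acid 18 to the terminal alkyne of lactone 15 sets C10.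
4. Lactone 15 (first ring, trans α-methylene-γ-butyrolactone, C1 and C14) comes from phosphoric-acid-catalysed allylboration/lactonisation of enynal 6 with (Z)-allylboronate 12.
5. Enynal 6 comes from geranyl acetate, boronate 12 from 4-bromo-2-methylbut-1-ene, and acid 18 from ethyl 1-bromocyclobutanecarboxylate.

Locants (cembrane numbering): C1 ring-fusion CH; C2, C3 CH2; C4 (bears C18); C5; C6, C7 CH2; C8 butenolide α-carbon (C19 its carbonyl); C9 butenolide =CH; C10 butenolide O–CH; C11 CH2; C12 (bears C20 methyl)=C13; C14 lactone O–CH; C15(=C17H2)–C16(=O)–O. The target is (1R,5R,10R,14S).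

Assumption: the enantiomer of the diphosphine (step 9) is that expected by analogy with simple substrates to give 10R; if the observed sense is reversed, the mirror-image catalyst is used. For the chiral phosphoric acid (step 7), the enantiomer that gives 14S is meant.

## Route

Step 1
Reactants: 1 geranyl acetate [(2E)-3,7-dimethylocta-2,6-dien-1-yl acetate]
Product: 3 (2E)-3-methyl-6-oxohex-2-en-1-yl acetate, via ozonide 2 (not isolated)
Conditions: O3 (1.0 equiv), CH2Cl2, −78 °C; then Me2S, −78 °C → rt
Reagents that add atoms: ozone, [O-][O+]=O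
Why: Criegee ozonolysis is selective for the electron-rich 6,7-alkene because the 2,3-alkene is deactivated by the allylic acetate, so the E-trisubstituted alkene (the future C12=C13) is carried through untouched.

Step 2
Reactants: 3 (2E)-3-methyl-6-oxohex-2-en-1-yl acetate
Product: 5 (2E)-3-methylhept-2-en-6-yn-1-ol, via enynyl acetate 4 (not isolated)
Conditions: dimethyl (1-diazo-2-oxopropyl)phosphonate (1.3 equiv), K2CO3 (2.5 equiv), MeOH, 0 °C → rt
Reagents that add atoms: dimethyl (1-diazo-2-oxopropyl)phosphonate, COP(=O)(OC)C(=[N+]=[N-])C(C)=O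
Why: Seyferth–Gilbert homologation in its Ohira–Bestmann form turns the aldehyde into the terminal alkyne, and the same carbonate/methanol medium methanolyses the acetate.

Step 3
Reactants: 5 (2E)-3-methylhept-2-en-6-yn-1-ol
Product: 6 (2E)-3-methylhept-2-en-6-ynal
Conditions: activated MnO2 (15 equiv), CH2Cl2, rt
Reagents that add atoms: none
Why: MnO2 oxidation of the allylic alcohol is neutral and stops at the enal without E/Z isomerisation or attack on the alkyne.

Step 4
Reactants: 7 4-bromo-2-methylbut-1-ene
Product: 8 2-methylhex-1-en-5-yne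
Conditions: LiC≡CH·H2NCH2CH2NH2 (1.3 equiv), DMSO, 15 °C → rt; distil
Reagents that add atoms: lithium acetylide (used as its ethylenediamine complex), [Li]C#C
Why: SN2 alkylation of lithium acetylide by the unhindered primary bromide in DMSO, where substitution outruns E2.

Step 5
Reactants: 8 2-methylhex-1-en-5-yne
Product: 10 methyl 6-methylhept-6-en-2-ynoate, via lithium alkynide 9 (not isolated)
Conditions: n-BuLi (1.05 equiv), THF, −78 °C; then ClCO2Me, −78 → 0 °C
Reagents that add atoms: methyl chloroformate, COC(Cl)=O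
Why: Deprotonation and C-acylation of the terminal alkyne gives the ynoate needed for conjugate hydroalumination.

Step 6
Reactants: 10 methyl 6-methylhept-6-en-2-ynoate
Product: 12 methyl (2Z)-6-methyl-2-[(4,4,5,5-tetramethyl-1,3,2-dioxaborolan-2-yl)methyl]hepta-2,6-dienoate, via aluminium allenolate 11 (not isolated)
Conditions: i-Bu2AlH (1.3 equiv), HMPA (2.5 equiv), THF, 0 °C; then ICH2Bpin (1.5 equiv), 0 °C → rt
Reagents that add atoms: 2-(iodomethyl)-4,4,5,5-tetramethyl-1,3,2-dioxaborolane, ICB1OC(C)(C)C(C)(C)O1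
Why: Conjugate hydroalumination of the ynoate gives the allenolate, which is C-alkylated by the iodomethylboronate from the side of the β-hydrogen, placing the chain cis to the ester (Z), the geometry that later gives the trans lactone.

Step 7
Reactants: 6 (2E)-3-methylhept-2-en-6-ynal; 12 methyl (2Z)-6-methyl-2-[(4,4,5,5-tetramethyl-1,3,2-dioxaborolan-2-yl)methyl]hepta-2,6-dienoate
Product: 15 (4R,5S)-3-methylidene-4-(3-methylbut-3-en-1-yl)-5-[(1E)-2-methylhex-1-en-5-yn-1-yl]oxolan-2-one, via pinacol borate 13 (not isolated), via hydroxy ester 14 (not isolated)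
Conditions: TRIP [3,3'-bis(2,4,6-triisopropylphenyl)-BINOL hydrogen phosphate] (10 mol%, the enantiomer that furnishes the 14S lactone), 4 Å MS, toluene, 0 °C → rt; then H2O (3 equiv), p-TsOH·H2O (10 mol%), rt
Reagents that add atoms: none
Why: Chiral phosphoric acid-catalysed allylboration through a closed chair transition state, in which the acid activates the boronate and directs C–C bond formation to the Re face of the enal (14S), the Z boronate (chain trans to CH2B) fixes the anti relationship (1R), and acid-catalysed lactonisation then closes the trans α-methylene-γ-butyrolactone (first ring).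

Step 8
Reactants: 16 ethyl 1-bromocyclobutane-1-carboxylate
Product: 18 cyclobut-1-ene-1-carboxylic acid, via potassium cyclobutenecarboxylate 17 (not isolated)
Conditions: KOH (4 equiv), toluene, reflux; then aq. HCl, 0 °C; stored cold over BHT and used within days
Reagents that add atoms: potassium hydroxide, [K+].[OH-]
Why: E2 dehydrobromination and ester saponification in one pot (the hydroxide oxygen ends up in the carboxylate), with acidification liberating the strained acid.

Step 9
Reactants: 15 (4R,5S)-3-methylidene-4-(3-methylbut-3-en-1-yl)-5-[(1E)-2-methylhex-1-en-5-yn-1-yl]oxolan-2-one; 18 cyclobut-1-ene-1-carboxylic acid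
Product: 20 (3R,5E)-5-methyl-6-[(2S,3R)-4-methylidene-3-(3-methylbut-3-en-1-yl)-5-oxooxolan-2-yl]hexa-1,5-dien-3-yl cyclobut-1-ene-1-carboxylate, via terminal allene 19 (not isolated)
Conditions: [Rh(cod)Cl]2 (2.5 mol%), (S,S)-Cp-DIOP [cyclopentylidene-ketal analogue of DIOP] (6 mol%), 18 (1.5 equiv), BHT (5 mol%), ClCH2CH2Cl, 60 °C
Reagents that add atoms: none
Why: Proposed new method: catalyst-controlled, branched-selective hydro-acyloxylation of a terminal alkyne with a strained cycloalkenyl acid, in which O–H oxidative addition of 18 to monovalent rhodium gives a trivalent rhodium hydride that isomerises the alkyne to allene 19 (hydrometalation/β-hydride elimination), adds again to give a π-allyl rhodium carboxylate, and forms the C10–O bond by inner-sphere reductive elimination at the substituted terminus inside the chiral diphosphine pocket (10R, set by the catalyst because the lactone stereocentres are six atoms away); the conjugated, trisubstituted cyclobutene C=C and the exo-methylene lactone should be much poorer hydride acceptors than the alkyne and allene, so acid and lactone should survive; the closest known reaction type is the rhodium/DIOP-catalysed redox-neutral coupling of terminal alkynes or allenes with simple carboxylic acids to give branched allylic esters, which has not been shown with cyclobut-1-enecarboxylic acid or on an α-methylene lactone substrate.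

Step 10
Reactants: 20 (3R,5E)-5-methyl-6-[(2S,3R)-4-methylidene-3-(3-methylbut-3-en-1-yl)-5-oxooxolan-2-yl]hexa-1,5-dien-3-yl cyclobut-1-ene-1-carboxylate
Product: 21 ovatodiolide [(1R,10R,14S), 4E, 12E]
Conditions: second-generation Grubbs catalyst (H2IMes)(PCy3)Cl2Ru=CHPh (2 × 5 mol%), toluene, 0.5 mM, 80 °C, slow addition of 20
Reagents that add atoms: none
Why: Ring-opening/ring-closing metathesis cascade, in which the ruthenium alkylidene formed at the C9 vinyl group opens the strained cyclobutene to close the butenolide (C8=C9, second ring) and the new alkylidene at C5 closes the 14-membered carbocycle onto the 1,1-disubstituted alkene (C4=C5, third ring) with loss of ethene, E being the thermodynamically preferred geometry in this ring.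

Step 11
Reactants: 21 ovatodiolide
Product: 22 4-methylene-5β-hydroperoxyovatodiolide [(1R,5R,10R,14S)]
Conditions: O2, 5,10,15,20-tetraphenylporphyrin (0.5 mol%), CH2Cl2, −20 °C, white LED, stopped at about 80% conversion; chromatography at or below 5 °C
Reagents that add atoms: dioxygen (reacting as singlet oxygen), O=O
Why: Schenck ene reaction, in which singlet oxygen attacks the electron-rich C4=C5 alkene (C12=C13 is deactivated by the allylic C14–O bond and the two acrylate-type alkenes are inert) from its exposed outer face, the cis effect limits hydrogen abstraction to C18 or C6, and abstraction from the C18 methyl forms the C5–O bond (5R) and the C4=C18 methylene, the C4-hydroperoxide regioisomer being removed by chromatography.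

## Compound list

1 | geranyl acetate, (2E)-3,7-dimethylocta-2,6-dien-1-yl acetate | CC(C)=CCC/C(C)=C/COC(C)=O | starting material
2 | (2E)-5-(5,5-dimethyl-1,2,4-trioxolan-3-yl)-3-methylpent-2-en-1-yl acetate (ozonide, not isolated) | CC(=O)OC/C=C(\C)CCC1OOC(C)(C)O1 | intermediate
3 | (2E)-3-methyl-6-oxohex-2-en-1-yl acetate | CC(=O)OC/C=C(\C)CCC=O | intermediate
4 | (2E)-3-methylhept-2-en-6-yn-1-yl acetate (not isolated) | CC(=O)OC/C=C(\C)CCC#C | intermediate
5 | (2E)-3-methylhept-2-en-6-yn-1-ol | OC/C=C(\C)CCC#C | intermediate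
6 | (2E)-3-methylhept-2-en-6-ynal | O=C/C=C(\C)CCC#C | intermediate
7 | 4-bromo-2-methylbut-1-ene | C=C(C)CCBr | starting material
8 | 2-methylhex-1-en-5-yne | C=C(C)CCC#C | intermediate
9 | (5-methylhex-5-en-1-yn-1-yl)lithium (not isolated) | [Li]C#CCCC(C)=C | intermediate
10 | methyl 6-methylhept-6-en-2-ynoate | C=C(C)CCC#CC(=O)OC | intermediate
11 | diisobutylaluminium allenolate of 10, i-Bu2Al–O–C(OMe)=C=CH–CH2CH2C(CH3)=CH2 (not isolated) | C=C(C)CCC=C=C(OC)O[Al](CC(C)C)CC(C)C | intermediate
12 | methyl (2Z)-6-methyl-2-[(4,4,5,5-tetramethyl-1,3,2-dioxaborolan-2-yl)methyl]hepta-2,6-dienoate (chain cis to the ester) | C=C(C)CC/C=C(/CB1OC(C)(C)C(C)(C)O1)C(=O)OC | intermediate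
13 | methyl (3R,4S,5E)-6-methyl-2-methylidene-3-(3-methylbut-3-en-1-yl)-4-[(4,4,5,5-tetramethyl-1,3,2-dioxaborolan-2-yl)oxy]dec-5-en-9-ynoate (not isolated) | C=C(C(=O)OC)[C@@H](CCC(C)=C)[C@@H](OB1OC(C)(C)C(C)(C)O1)/C=C(\C)CCC#C | intermediate
14 | methyl (3R,4S,5E)-4-hydroxy-6-methyl-2-methylidene-3-(3-methylbut-3-en-1-yl)dec-5-en-9-ynoate (not isolated) | C=C(C(=O)OC)[C@@H](CCC(C)=C)[C@@H](O)/C=C(\C)CCC#C | intermediate
15 | (4R,5S)-3-methylidene-4-(3-methylbut-3-en-1-yl)-5-[(1E)-2-methylhex-1-en-5-yn-1-yl]oxolan-2-one (trans lactone) | C=C1C(=O)O[C@@H](/C=C(\C)CCC#C)[C@@H]1CCC(C)=C | intermediate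
16 | ethyl 1-bromocyclobutane-1-carboxylate | CCOC(=O)C1(Br)CCC1 | starting material
17 | potassium cyclobut-1-ene-1-carboxylate (not isolated) | [K+].[O-]C(=O)C1=CCC1 | intermediate
18 | cyclobut-1-ene-1-carboxylic acid | OC(=O)C1=CCC1 | intermediate
19 | (4R,5S)-3-methylidene-4-(3-methylbut-3-en-1-yl)-5-[(1E)-2-methylhexa-1,4,5-trien-1-yl]oxolan-2-one (not isolated) | C=C1C(=O)O[C@@H](/C=C(\C)CC=C=C)[C@@H]1CCC(C)=C | intermediate
20 | (3R,5E)-5-methyl-6-[(2S,3R)-4-methylidene-3-(3-methylbut-3-en-1-yl)-5-oxooxolan-2-yl]hexa-1,5-dien-3-yl cyclobut-1-ene-1-carboxylate | C=C1C(=O)O[C@@H](/C=C(\C)C[C@H](C=C)OC(=O)C2=CCC2)[C@@H]1CCC(C)=C | intermediate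
21 | ovatodiolide: 14-membered carbocycle with 4E and 12E trisubstituted alkenes, C8/C19/O–C10 bridging butenolide and trans-fused C1/C14 α-methylene-γ-lactone, (1R,10R,14S) | C=C1C(=O)O[C@H]2/C=C(\C)C[C@@H]3C=C(CC/C=C(\C)CC[C@H]12)C(=O)O3 | intermediate
22 | 4-methylene-5β-hydroperoxyovatodiolide, (1R,5R,10R,14S) | C=C1C(=O)O[C@H]2/C=C(\C)C[C@@H]3C=C(CC[C@@H](OO)C(=C)CC[C@H]12)C(=O)O3 | target

## Step count and risks

Total step count: 11. Longest linear sequence: 7 steps (steps 1, 2, 3, 7, 9, 10, 11 from geranyl acetate; the boronate branch, steps 4, 5, 6, 7, 9, 10, 11, is equally long).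

Steps most likely to fail:

**Step 9 (the proposed new C–O coupling).** The risks are rhodium-hydride isomerisation of the exo-methylene lactone, polymerisation of the strained acid, or poor control at C10. The fallback uses only known chemistry. It sets out from boronate 12 and acid 18 (with purchased acrolein and propargyl bromide) and comes back at 20. The C10–O stereocentre is made by classical means and the acid is attached by ordinary esterification. Zinc-mediated propargylation of acrolein gives racemic hex-1-en-5-yn-3-ol F4. Sharpless kinetic resolution (Ti(OiPr)4, L-(+)-diisopropyl tartrate, t-BuOOH, 4 Å MS, CH2Cl2, −20 °C) leaves (3R)-hex-1-en-5-yn-3-ol F5, while the S enantiomer is removed as the epoxy alcohol (1S)-1-[(2R)-oxiran-2-yl]but-3-yn-1-ol F6. Negishi carboalumination of F5 (Me3Al, Cp2ZrCl2, CH2Cl2), then n-BuLi and paraformaldehyde, gives (2E,5R)-3-methylhepta-2,6-diene-1,5-diol F7. TEMPO/PhI(OAc)2 oxidises only the primary alcohol to give (2E,5R)-5-hydroxy-3-methylhepta-2,6-dienal F8. Allylboration of F8 with 12 under the conditions of step 7 gives methyl (3R,4S,5E,8R)-4,8-dihydroxy-6-methyl-2-methylidene-3-(3-methylbut-3-en-1-yl)deca-5,9-dienoate F9. This lactonises to (4R,5S)-5-[(1E,4R)-4-hydroxy-2-methylhexa-1,5-dien-1-yl]-3-methylidene-4-(3-methylbut-3-en-1-yl)oxolan-2-one F10. Steglich esterification of F10 with 18 (EDC, DMAP, CH2Cl2, 0 °C) gives 20.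

**Step 10 (cascade metathesis).** The risks are oligomerisation of the strained ester or a poor E/Z ratio at C4=C5. The fallback sets out from 20 and comes back at 21, and it separates ring opening from macrocyclisation. Under ethene (1 atm) with the same ruthenium catalyst, 20 undergoes ring-opening cross-metathesis to the acyclic triene ester (3R,5E)-5-methyl-6-[(2S,3R)-4-methylidene-3-(3-methylbut-3-en-1-yl)-5-oxooxolan-2-yl]hexa-1,5-dien-3-yl 2-methylidenehex-5-enoate F11. F11 closes the five-membered butenolide in the same flask to give the isolable (4R,5S)-5-[(1E)-3-[(2R)-4-(but-3-en-1-yl)-5-oxo-2,5-dihydrofuran-2-yl]-2-methylprop-1-en-1-yl]-3-methylidene-4-(3-methylbut-3-en-1-yl)oxolan-2-one F12. The 14-membered ring is then closed in a dedicated step by ring-closing metathesis of the terminal vinyl and 1,1-disubstituted alkenes with the molybdenum alkylidene Mo(NAr)(CHCMe2Ph)[OCMe(CF3)2]2 (Ar = 2,6-diisopropylphenyl) at high dilution, which can be run to the E/Z equilibrium without competing ring-opening oligomerisation.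

**Step 7 (allylboration of an ester-deactivated boronate under phosphoric acid control).** The risks are slow conversion or low enantioselectivity. The fallback sets out from 8 and comes back at 15, and it moves stereocontrol from the catalyst to a covalently bound auxiliary. Alkynide 9 (from 8 and n-BuLi) is acylated with 8-phenylmenthyl chloroformate (enantiomer chosen for the 14S configuration of 15) to give 5-methyl-2-(2-phenylpropan-2-yl)cyclohexyl 6-methylhept-6-en-2-ynoate F1. Hydroalumination and borylmethylation as in step 6 give 5-methyl-2-(2-phenylpropan-2-yl)cyclohexyl (2Z)-6-methyl-2-[(4,4,5,5-tetramethyl-1,3,2-dioxaborolan-2-yl)methyl]hepta-2,6-dienoate F2. Sc(OTf)3-catalysed allylboration of 6 with F2 (toluene, −40 °C → rt), with face selection coming from the π-shielding auxiliary, gives after aqueous work-up 5-methyl-2-(2-phenylpropan-2-yl)cyclohexyl (3R,4S,5E)-4-hydroxy-6-methyl-2-methylidene-3-(3-methylbut-3-en-1-yl)dec-5-en-9-ynoate F3. Lactonisation with p-TsOH expels the auxiliary and returns 15.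

Further compounds
F1 | step 7 | 5-methyl-2-(2-phenylpropan-2-yl)cyclohexyl 6-methylhept-6-en-2-ynoate (one enantiomer; the SMILES of F1–F3 omit the configuration of the 8-phenylmenthyl group) | CC(C)(c1ccccc1)C1CCC(C)CC1OC(=O)C#CCCC(C)=C
F2 | step 7 | 5-methyl-2-(2-phenylpropan-2-yl)cyclohexyl (2Z)-6-methyl-2-[(4,4,5,5-tetramethyl-1,3,2-dioxaborolan-2-yl)methyl]hepta-2,6-dienoate | CC(C)(c1ccccc1)C1CCC(C)CC1OC(=O)/C(CB2OC(C)(C)C(C)(C)O2)=C\CCC(C)=C
F3 | step 7 | 5-methyl-2-(2-phenylpropan-2-yl)cyclohexyl (3R,4S,5E)-4-hydroxy-6-methyl-2-methylidene-3-(3-methylbut-3-en-1-yl)dec-5-en-9-ynoate | CC(C)(c1ccccc1)C1CCC(C)CC1OC(=O)C(=C)[C@@H](CCC(C)=C)[C@@H](O)/C=C(\C)CCC#C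
F4 | step 9 | racemic hex-1-en-5-yn-3-ol | C=CC(O)CC#C
F5 | step 9 | (3R)-hex-1-en-5-yn-3-ol | C=C[C@H](O)CC#C
F6 | step 9 | (1S)-1-[(2R)-oxiran-2-yl]but-3-yn-1-ol | C#CC[C@H](O)[C@H]1CO1
F7 | step 9 | (2E,5R)-3-methylhepta-2,6-diene-1,5-diol | OC/C=C(\C)C[C@@H](O)C=C
F8 | step 9 | (2E,5R)-5-hydroxy-3-methylhepta-2,6-dienal | O=C/C=C(\C)C[C@@H](O)C=C
F9 | step 9 | methyl (3R,4S,5E,8R)-4,8-dihydroxy-6-methyl-2-methylidene-3-(3-methylbut-3-en-1-yl)deca-5,9-dienoate | C=C(C(=O)OC)[C@@H](CCC(C)=C)[C@@H](O)/C=C(\C)C[C@@H](O)C=C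
F10 | step 9 | (4R,5S)-5-[(1E,4R)-4-hydroxy-2-methylhexa-1,5-dien-1-yl]-3-methylidene-4-(3-methylbut-3-en-1-yl)oxolan-2-one | C=C1C(=O)O[C@@H](/C=C(\C)C[C@@H](O)C=C)[C@@H]1CCC(C)=C
F11 | step 10 | (3R,5E)-5-methyl-6-[(2S,3R)-4-methylidene-3-(3-methylbut-3-en-1-yl)-5-oxooxolan-2-yl]hexa-1,5-dien-3-yl 2-methylidenehex-5-enoate | C=C1C(=O)O[C@@H](/C=C(\C)C[C@H](C=C)OC(=O)C(=C)CCC=C)[C@@H]1CCC(C)=C
F12 | step 10 | (4R,5S)-5-[(1E)-3-[(2R)-4-(but-3-en-1-yl)-5-oxo-2,5-dihydrofuran-2-yl]-2-methylprop-1-en-1-yl]-3-methylidene-4-(3-methylbut-3-en-1-yl)oxolan-2-one | C=C1C(=O)O[C@@H](/C=C(\C)C[C@@H]2C=C(CCC=C)C(=O)O2)[C@@H]1CCC(C)=C
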